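1. The strategy rests on ring A (C4a, C5–H, C6–OH, C7–H, C8–OH, C8a), a resorcinol fused to ring B with C8–OH peri to the C1 carbonyl (C1 lies between C8a and the chloride carbon C2); this 1,3-dioxygen pattern is the imprint of 1-methoxy-1,3-bis(trimethylsilyloxy)buta-1,3-diene, so ring A is made last by disconnecting C4a–C5 and C8–C8a.
2. The dienophile is the chiral ring-B ene-dione with its methoxy leaving group on C8a, not C4a: in this class of cycloaromatisation the diene CH2 terminus bonds to the unsubstituted alkene carbon and the ester-level carbon to the carbon carrying the leaving group, so only the C8a-methoxy isomer puts C8–OH beside C1 (a C4a-methoxy isomer would give the 5,7-diol); the tertiary OH is capped as a trimethylsilyl ether.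
3. Ring B: the trans chlorohydrin comes from chloride opening (inversion at C2) of the (1S,6R)-epoxide, made by cinchona phase-transfer epoxidation of the methoxyquinone whose OMe sits beside the carbonyl next to the methyl-bearing carbon.
4. The quinone comes from oxidation of 6-methoxy-2-methyl-3-(C15 chain)phenol, assembled by copper-mediated coupling of brominated 2-methoxy-6-methylphenol (as its carbamate) with the C15 allylic bromide (geranyl bromide, triethyl phosphonoacetate, acetone).
5. Ring order: ring B derives from the starting arene (dearomatised through the quinone), ring A is closed last in one operation, and global desilylation ends the route.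

Key step: step 15

Remark on names: ring positions follow the numbering above (C1 carbonyl, C2 with Cl and CH3, C3 with OH and side chain, C4 carbonyl, C4a/C8a fusion); "C15 chain" means (4E)-5,9-dimethyl-2-(propan-2-ylidene)deca-4,8-dien-1-yl, i.e. ring–CH2–C(=CMe2)–CH2–CH=C(Me)–CH2CH2–CH=CMe2; the target is (2R,3S) with Cl and OH trans.
The cinchona salt in step 10 is defined as the pseudoenantiomer delivering the peroxide to the quinone face that gives the (1S,6R)-epoxide; the first run shows the sense of induction.

**Step 1**
Reactants: 1 triethyl phosphonoacetate; 2 geranyl bromide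
Product: 3 ethyl (4E)-2-(diethoxyphosphoryl)-5,9-dimethyldeca-4,8-dienoate (racemic at C2)
Conditions: NaH, THF, 0 → 23 °C
Reagents that add atoms: none
Why: SN2 C-alkylation of the stabilised phosphonoacetate sodium enolate with a primary allylic bromide is reliable, and a slight excess of the phosphonate suppresses dialkylation.

**Step 2**
Reactants: 3 ethyl (4E)-2-(diethoxyphosphoryl)-5,9-dimethyldeca-4,8-dienoate
Product: 4 ethyl (4E)-5,9-dimethyl-2-(propan-2-ylidene)deca-4,8-dienoate
Conditions: NaH, THF, 0 °C; acetone (excess), reflux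
Reagents that add atoms: acetone, CC(C)=O
Why: Horner–Wadsworth–Emmons olefination of the α-substituted phosphonate anion with acetone should give the tetrasubstituted alkene, which has no geometry to control because the two new methyl groups are identical, and excess ketone with heating offsets the slow addition.

**Step 3**
Reactants: 4 ethyl (4E)-5,9-dimethyl-2-(propan-2-ylidene)deca-4,8-dienoate
Product: 5 (4E)-5,9-dimethyl-2-(propan-2-ylidene)deca-4,8-dien-1-ol
Conditions: i-Bu2AlH, CH2Cl2, −78 → 0 °C; aq. potassium sodium tartrate
Reagents that add atoms: none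
Why: 1,2-reduction of the conjugated ester by the aluminium hydride gives the allylic alcohol and leaves the alkenes untouched.

**Step 4**
Reactants: 5 (4E)-5,9-dimethyl-2-(propan-2-ylidene)deca-4,8-dien-1-ol
Product: 6 (5E)-3-(bromomethyl)-2,6,10-trimethylundeca-2,5,9-triene (the C15 allylic bromide)
Conditions: PBr3, Et2O, −10 °C
Reagents that add atoms: phosphorus tribromide, BrP(Br)Br
Why: Bromination of the primary allylic alcohol through its phosphite ester (SN2) at low temperature keeps the thermodynamically preferred primary allylic bromide and the E alkene.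

**Step 5**
Reactants: 7 2-methoxy-6-methylphenol
Product: 8 2-methoxy-6-methylphenyl N,N-diethylcarbamate
Conditions: NaH, THF, 0 °C; Et2NCOCl, 0 → 23 °C
Reagents that add atoms: N,N-diethylcarbamoyl chloride, CCN(CC)C(=O)Cl
Why: O-carbamoylation of the sodium phenoxide damps the phenol oxygen so that the methoxy group becomes the dominant director in step 6, and the carbamate is inert to organolithium reagents at −78 °C.

**Step 6**
Reactants: 8 2-methoxy-6-methylphenyl N,N-diethylcarbamate
Product: 9 3-bromo-6-methoxy-2-methylphenyl N,N-diethylcarbamate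
Conditions: NBS, MeCN, 0 → 23 °C, dark
Reagents that add atoms: N-bromosuccinimide, O=C1CCC(=O)N1Br
Why: Electrophilic aromatic bromination goes para to the methoxy group (the position beside the ring methyl), the pattern known for O-acylated guaiacols, so the bromine marks the carbon that will carry the side chain.

**Step 7**
Reactants: 9 3-bromo-6-methoxy-2-methylphenyl N,N-diethylcarbamate; 6 (5E)-3-(bromomethyl)-2,6,10-trimethylundeca-2,5,9-triene
Product: 12 6-methoxy-2-methyl-3-(C15 chain)phenyl N,N-diethylcarbamate, via aryllithium 10 (not isolated), via arylcopper 11 (not isolated)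
Conditions: n-BuLi, THF, −78 °C; CuBr·SMe2 (monovalent copper), −78 → −40 °C; 6, −78 → 0 °C
Reagents that add atoms: none
Why: Bromine–lithium exchange, transmetalation to monovalent copper and SN2 allylation of the arylcopper by the primary allylic bromide should give the linear product, since SN2′ attack at the fully substituted γ-carbon would have to build a quaternary benzylic centre.

**Step 8**
Reactants: 12 6-methoxy-2-methyl-3-(C15 chain)phenyl N,N-diethylcarbamate
Product: 13 6-methoxy-2-methyl-3-(C15 chain)phenol
Conditions: LiAlH4, THF, 0 → 23 °C; aq. potassium sodium tartrate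
Reagents that add atoms: none
Why: Reductive cleavage of the aryl carbamate by the aluminium hydride frees the phenol, while the alkenes and the aryl methyl ether are inert.

**Step 9**
Reactants: 13 6-methoxy-2-methyl-3-(C15 chain)phenol
Product: 14 5-methoxy-3-methyl-2-(C15 chain)cyclohexa-2,5-diene-1,4-dione
Conditions: O2 (1 atm), Co(salen) [N,N′-bis(salicylidene)ethylenediamine complex of divalent cobalt] 10 mol %, MeCN, 23 °C
Reagents that add atoms: dioxygen, O=O
Why: Cobalt–salen catalysed aerobic oxidation of a 2,6-disubstituted phenol with a free para position gives the para-quinone, which places the methoxy group beside the carbonyl that neighbours the methyl-bearing carbon.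

**Step 10**
Reactants: 14 5-methoxy-3-methyl-2-(C15 chain)cyclohexa-2,5-diene-1,4-dione
Product: 15 (1S,6R)-3-methoxy-1-methyl-6-(C15 chain)-7-oxabicyclo[4.1.0]hept-3-ene-2,5-dione
Conditions: t-BuOOH, N-benzylquininium or N-benzylquinidinium chloride (10 mol %, the one that delivers the (1S,6R)-epoxide), aq. NaOH (cat.), PhMe, −10 °C
Reagents that add atoms: tert-butyl hydroperoxide, CC(C)(C)OO
Why: In this Weitz–Scheffer epoxidation under chiral cinchona phase-transfer catalysis the peroxide anion adds only to the dialkyl alkene, because the methoxy-bearing alkene is a deactivated vinylogous ester, and the chiral ion pair selects the quinone face, setting both ring stereocentres as the cis-fused (1S,6R)-epoxide.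

**Step 11**
Reactants: 15 (1S,6R)-3-methoxy-1-methyl-6-(C15 chain)-7-oxabicyclo[4.1.0]hept-3-ene-2,5-dione
Product: 16 (5S,6R)-6-chloro-5-hydroxy-2-methoxy-6-methyl-5-(C15 chain)cyclohex-2-ene-1,4-dione
Conditions: LiCl, AcOH, THF, 0 → 23 °C
Reagents that add atoms: lithium chloride, [Li+].[Cl-]
Why: Acid-assisted SN2 opening of the epoxy ketone by chloride with inversion should occur at the methyl-bearing carbon, which is the less hindered epoxide carbon and lies α to the more electron-poor carbonyl (the other carbonyl is a vinylogous ester), giving the trans chlorohydrin with C2 R and C3 S.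

**Step 12**
Reactants: 16 (5S,6R)-6-chloro-5-hydroxy-2-methoxy-6-methyl-5-(C15 chain)cyclohex-2-ene-1,4-dione
Product: 17 (5S,6R)-6-chloro-2-methoxy-6-methyl-5-(C15 chain)-5-(trimethylsilyloxy)cyclohex-2-ene-1,4-dione
Conditions: Me3SiOTf, 2,6-lutidine, CH2Cl2, −78 °C
Reagents that add atoms: trimethylsilyl trifluoromethanesulfonate, C[Si](C)(C)OS(=O)(=O)C(F)(F)F
Why: Silyl triflate silylation of the hindered tertiary alcohol is clean because neither ketone is enolisable, and the cap blocks retro-aldol cleavage and epoxide re-closure and removes the hydroxyl hydrogen bond to the C4 carbonyl before the annulation.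

**Step 13**
Reactants: 18 methyl acetoacetate
Product: 19 methyl 3-(trimethylsilyloxy)but-2-enoate (alkene isomer mixture)
Conditions: Me3SiCl, Et3N, hexane, 23 °C
Reagents that add atoms: chlorotrimethylsilane, C[Si](C)(C)Cl
Why: O-silylation of the β-keto ester enol under amine base is the standard first stage of the bis(silyloxy)diene preparation.

**Step 14**
Reactants: 19 methyl 3-(trimethylsilyloxy)but-2-enoate
Product: 20 1-methoxy-1,3-bis(trimethylsilyloxy)buta-1,3-diene (used as the isomer mixture formed)
Conditions: LiN(i-Pr)2, THF, −78 °C; Me3SiCl, −78 → 0 °C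
Reagents that add atoms: chlorotrimethylsilane, C[Si](C)(C)Cl
Why: γ-Deprotonation of the silyl enol ether ester to the dienolate and O-silylation gives the ketene-acetal diene.

**Step 15**
Reactants: 17 (5S,6R)-6-chloro-2-methoxy-6-methyl-5-(C15 chain)-5-(trimethylsilyloxy)cyclohex-2-ene-1,4-dione; 20 1-methoxy-1,3-bis(trimethylsilyloxy)buta-1,3-diene
Product: 22 (2R,3S)-2-chloro-8-hydroxy-2-methyl-3-(C15 chain)-3,6-bis(trimethylsilyloxy)-2,3-dihydronaphthalene-1,4-dione, via cycloadduct 21 (not isolated)
Conditions: 20 (3 equiv), PhMe, 23 → 70 °C; then SiO2, CH2Cl2, 23 °C (brief); crude 22 is carried on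
Reagents that add atoms: none
Why: The electron-rich diene 20 adds to the only electron-poor alkene of 17 in an asynchronous Diels–Alder reaction (in the polar limit a Mukaiyama–Michael addition followed by a Claisen-type closure), its CH2 terminus bonding to C4a and its ester-level carbon to C8a to give cycloadduct 21, which loses methanol across C4a–C8a (E1cB through the C4 enol) and methoxytrimethylsilane from the C8 ketal and then enolises to the resorcinol. The closest known reaction type is the cycloaromatisation of 1,3-bis(silyloxy)dienes with halogen- or alkoxy-substituted quinones and ene-diones, in which the ester-level carbon ends on the carbon that carries the leaving group. Ring A is closed as a six-membered carbocycle in the suprafacial [4+2] mode, which in the stepwise picture is a 6-exo-trig attack of the C8a enolate on the ester-level C8. No new stereocentre survives, because the sp3 centres C4a, C8 and C8a of 21 are erased on aromatisation, and the quaternary, non-enolisable C2 and C3 are not touched. The selectivity needed is regiochemical (C5 to C4a, C8 to C8a): the methoxy group on C8a turns the C4 carbonyl into a weakly accepting vinylogous ester carbonyl, so the C1 ketone, further activated by the α-chlorine, polarises the alkene and makes C4a the electrophilic carbon, while the absence of a Lewis acid and the silyl cap on the C3 oxygen disfavour ipso addition–elimination at C8a. Chemoselectivity follows because the trisubstituted alkenes of the side chain are not dienophiles and no oxidant or strong acid is present.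

**Step 16**
Reactants: 22 (2R,3S)-2-chloro-8-hydroxy-2-methyl-3-(C15 chain)-3,6-bis(trimethylsilyloxy)-2,3-dihydronaphthalene-1,4-dione
Product: 23 (2R,3S)-2-chloro-3,6,8-trihydroxy-2-methyl-3-(C15 chain)-2,3-dihydronaphthalene-1,4-dione (CNP0351608.1)
Conditions: citric acid, MeOH, 23 °C
Reagents that add atoms: none
Why: Acid-catalysed methanolysis cleaves the aryl and the tertiary trimethylsilyl ethers, and the tertiary chloride, the α-ketol and the side-chain alkenes should tolerate dilute citric acid at room temperature.

**Compound list**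

1 | triethyl phosphonoacetate | CCOC(=O)CP(=O)(OCC)OCC | starting material
2 | geranyl bromide | CC(C)=CCC/C(C)=C/CBr | starting material
3 | ethyl (4E)-2-(diethoxyphosphoryl)-5,9-dimethyldeca-4,8-dienoate (racemic) | CC(C)=CCC/C(C)=C/CC(C(=O)OCC)P(=O)(OCC)OCC | intermediate
4 | ethyl (4E)-5,9-dimethyl-2-(propan-2-ylidene)deca-4,8-dienoate | CC(C)=CCC/C(C)=C/CC(C(=O)OCC)=C(C)C | intermediate
5 | (4E)-5,9-dimethyl-2-(propan-2-ylidene)deca-4,8-dien-1-ol | CC(C)=CCC/C(C)=C/CC(CO)=C(C)C | intermediate
6 | (5E)-3-(bromomethyl)-2,6,10-trimethylundeca-2,5,9-triene | CC(C)=CCC/C(C)=C/CC(CBr)=C(C)C | intermediate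
7 | 2-methoxy-6-methylphenol | COc1cccc(C)c1O | starting material
8 | 2-methoxy-6-methylphenyl N,N-diethylcarbamate | CCN(CC)C(=O)Oc1c(C)cccc1OC | intermediate
9 | 3-bromo-6-methoxy-2-methylphenyl N,N-diethylcarbamate | CCN(CC)C(=O)Oc1c(C)c(Br)ccc1OC | intermediate
10 | [3-(diethylcarbamoyloxy)-4-methoxy-2-methylphenyl]lithium (formed in situ) | CCN(CC)C(=O)Oc1c(C)c([Li])ccc1OC | intermediate
11 | [3-(diethylcarbamoyloxy)-4-methoxy-2-methylphenyl]copper (formed in situ) | CCN(CC)C(=O)Oc1c(C)c([Cu])ccc1OC | intermediate
12 | 6-methoxy-2-methyl-3-(C15 chain)phenyl N,N-diethylcarbamate | CC(C)=CCC/C(C)=C/CC(Cc1ccc(OC)c(OC(=O)N(CC)CC)c1C)=C(C)C | intermediate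
13 | 6-methoxy-2-methyl-3-(C15 chain)phenol | CC(C)=CCC/C(C)=C/CC(Cc1ccc(OC)c(O)c1C)=C(C)C | intermediate
14 | 5-methoxy-3-methyl-2-(C15 chain)cyclohexa-2,5-diene-1,4-dione | CC(C)=CCC/C(C)=C/CC(CC1=C(C)C(=O)C(OC)=CC1=O)=C(C)C | intermediate
15 | (1S,6R)-3-methoxy-1-methyl-6-(C15 chain)-7-oxabicyclo[4.1.0]hept-3-ene-2,5-dione | CC(C)=CCC/C(C)=C/CC(C[C@@]12O[C@]1(C)C(=O)C(OC)=CC2=O)=C(C)C | intermediate
16 | (5S,6R)-6-chloro-5-hydroxy-2-methoxy-6-methyl-5-(C15 chain)cyclohex-2-ene-1,4-dione | CC(C)=CCC/C(C)=C/CC(C[C@]1(O)C(=O)C=C(OC)C(=O)[C@]1(C)Cl)=C(C)C | intermediate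
17 | (5S,6R)-6-chloro-2-methoxy-6-methyl-5-(C15 chain)-5-(trimethylsilyloxy)cyclohex-2-ene-1,4-dione | CC(C)=CCC/C(C)=C/CC(C[C@]1(O[Si](C)(C)C)C(=O)C=C(OC)C(=O)[C@]1(C)Cl)=C(C)C | intermediate
18 | methyl acetoacetate | CC(=O)CC(=O)OC | starting material
19 | methyl 3-(trimethylsilyloxy)but-2-enoate | COC(=O)C=C(C)O[Si](C)(C)C | intermediate
20 | 1-methoxy-1,3-bis(trimethylsilyloxy)buta-1,3-diene | C=C(O[Si](C)(C)C)C=C(OC)O[Si](C)(C)C | intermediate
21 | (2R,3S)-2-chloro-8,8a-dimethoxy-2-methyl-3-(C15 chain)-3,6,8-tris(trimethylsilyloxy)-2,3,4a,5,8,8a-hexahydronaphthalene-1,4-dione (cycloadduct, mixture at C4a, C8, C8a, formed in situ) | CC(C)=CCC/C(C)=C/CC(C[C@]1(O[Si](C)(C)C)C(=O)C2CC(O[Si](C)(C)C)=CC(OC)(O[Si](C)(C)C)C2(OC)C(=O)[C@]1(C)Cl)=C(C)C | intermediate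
22 | (2R,3S)-2-chloro-8-hydroxy-2-methyl-3-(C15 chain)-3,6-bis(trimethylsilyloxy)-2,3-dihydronaphthalene-1,4-dione | CC(C)=CCC/C(C)=C/CC(C[C@]1(O[Si](C)(C)C)C(=O)c2cc(O[Si](C)(C)C)cc(O)c2C(=O)[C@]1(C)Cl)=C(C)C | intermediate
23 | (2R,3S)-2-chloro-3,6,8-trihydroxy-2-methyl-3-(C15 chain)-2,3-dihydronaphthalene-1,4-dione (CNP0351608.1) | CC(C)=CCC/C(C)=C/CC(C[C@]1(O)C(=O)c2cc(O)cc(O)c2C(=O)[C@]1(C)Cl)=C(C)C | target

**Step count:** 16 steps in total. The longest linear sequence is 12 steps (steps 1–4, 7–12, 15, 16).

**Steps most likely to fail**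

1. Step 15. The methoxy-substituted alkene is a donor-deactivated dienophile, so the cycloaddition may be slower than loss of the diene by desilylation, and a polar ipso addition–elimination at C8a could erode the regiochemistry. The fallback exchanges methoxy for chloride, the leaving group with the firmest record in this annulation. It sets out from epoxide 15. LiOH in THF–water at 0 °C hydrolyses the vinylogous ester to (1S,6R)-3-hydroxy-1-methyl-6-(C15 chain)-7-oxabicyclo[4.1.0]hept-3-ene-2,5-dione F1. Oxalyl chloride with catalytic DMF in CH2Cl2 at 0 °C converts this vinylogous acid into (1S,6R)-3-chloro-1-methyl-6-(C15 chain)-7-oxabicyclo[4.1.0]hept-3-ene-2,5-dione F2. LiCl/AcOH as in step 11 gives (5S,6R)-2,6-dichloro-5-hydroxy-6-methyl-5-(C15 chain)cyclohex-2-ene-1,4-dione F3, and Me3SiOTf/2,6-lutidine as in step 12 gives its trimethylsilyl ether F4. F4 should react with diene 20 in THF at −30 → 23 °C with loss of hydrogen chloride and methoxytrimethylsilane, and the route is re-joined at 22.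

2. Step 10. Facial selectivity may be poor on a tetrasubstituted quinone alkene, and hydroxide or peroxide may displace the methoxy group. The fallback gives up catalyst control: it sets out from quinone 14, which is epoxidised without a chiral catalyst (t-BuOOH, DBU, CH2Cl2, 0 °C) to racemic 3-methoxy-1-methyl-6-(C15 chain)-7-oxabicyclo[4.1.0]hept-3-ene-2,5-dione F5. The enantiomers are separated by preparative chromatography on a chiral stationary phase, and the (1S,6R)-enantiomer re-joins the route as 15.

3. Step 11. Substitution at a fully substituted carbon may be sluggish, and forcing it with stronger acid risks ionisation toward the side-chain-bearing carbon and protonation of the polyene. The fallback activates the epoxide with silicon instead of a proton. It sets out from 15: Me3SiCl with catalytic Bu4NCl in CH2Cl2 at 0 → 23 °C should open the epoxide through a silyloxonium–chloride ion pair at the less hindered carbon and deliver the O-silylated chlorohydrin directly. Steps 11 and 12 then merge, no free α-ketol is formed, and the route is re-joined at 17 without any new compound.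

**Further compounds**

F1 | step 15 | (1S,6R)-3-hydroxy-1-methyl-6-(C15 chain)-7-oxabicyclo[4.1.0]hept-3-ene-2,5-dione | CC(C)=CCC/C(C)=C/CC(C[C@@]12O[C@]1(C)C(=O)C(O)=CC2=O)=C(C)C
F2 | step 15 | (1S,6R)-3-chloro-1-methyl-6-(C15 chain)-7-oxabicyclo[4.1.0]hept-3-ene-2,5-dione | CC(C)=CCC/C(C)=C/CC(C[C@@]12O[C@]1(C)C(=O)C(Cl)=CC2=O)=C(C)C
F3 | step 15 | (5S,6R)-2,6-dichloro-5-hydroxy-6-methyl-5-(C15 chain)cyclohex-2-ene-1,4-dione | CC(C)=CCC/C(C)=C/CC(C[C@]1(O)C(=O)C=C(Cl)C(=O)[C@]1(C)Cl)=C(C)C
F4 | step 15 | (5S,6R)-2,6-dichloro-6-methyl-5-(C15 chain)-5-(trimethylsilyloxy)cyclohex-2-ene-1,4-dione | CC(C)=CCC/C(C)=C/CC(C[C@]1(O[Si](C)(C)C)C(=O)C=C(Cl)C(=O)[C@]1(C)Cl)=C(C)C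
F5 | step 10 | racemic 3-methoxy-1-methyl-6-(C15 chain)-7-oxabicyclo[4.1.0]hept-3-ene-2,5-dione (cis-fused) | CC(C)=CCC/C(C)=C/CC(CC12OC1(C)C(=O)C(OC)=CC2=O)=C(C)C
F0 | step 11 | none | none
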